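The flavonol is cut at the O1–C8a aryl ether bond of ring C. The feature exploited lies in ring A: the two carbons flanking C4a, C8a and C5, both carry oxygen and both sit ortho to the C4 acyl group, so a locally symmetric 2,6-difluoro-4-alkoxybenzoyl unit can serve them one after the other. The precursor is a 2-(methoxymethoxy)-1,3-diaryl-1,3-diketone; its enolate oxygen displaces either fluoride, which in one operation closes ring C, erases the only stereocentre and leaves C5–F as an activated handle. MOM marks the oxygens to be sulfated (O3, O7, O4'), benzyl those that stay free (O5, O3'), so sulfation is exhaustive and hydrogenolysis ends the route.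

Key step: step 7

Assumption: the target is taken as the fully protonated tris(hydrogen sulfate) as drawn; because aryl hydrogen sulfates hydrolyse autocatalytically, the sulfate esters are carried as triethylammonium salts and the acid form is released only in the last operation. The target has no stereocentre.

Step 1
Reactants: 1 2,6-difluoro-4-hydroxybenzoic acid
Product: 3 2,6-difluoro-4-(methoxymethoxy)benzoic acid, via MOM ester MOM ether 2 (not isolated)
Conditions: MOMCl (2.4 equiv), i-Pr2NEt (3 equiv), THF, 0 °C → rt; then 1 M aq LiOH (5 equiv), rt; cold 1 M HCl to pH 3, immediate EtOAc extraction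
Reagents that add atoms: chloromethyl methyl ether (MOMCl), COCCl; LiOH, [Li+].[OH-] (one carboxyl oxygen of 3)
Why: Double Williamson-type O-alkylation of phenoxide and carboxylate followed by saponification should leave only the aryl MOM ether, because the acyloxymethyl ester is an activated ester that hydroxide cleaves at room temperature, aryl acetals are inert to base, and the carboxylate formed switches off SNAr at the C–F carbons.

Step 2
Reactants: 4 3',4'-dihydroxyacetophenone
Product: 5 1-[3-hydroxy-4-(methoxymethoxy)phenyl]ethan-1-one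
Conditions: MOMCl (1.05 equiv), K2CO3 (1.1 equiv), acetone, 0 °C → rt; chromatography
Reagents that add atoms: chloromethyl methyl ether (MOMCl), COCCl
Why: Regioselective Williamson-type O-alkylation: the 4'-OH is conjugated with the para acetyl group and is the more acidic phenol, so one equivalent of weak base ionises it preferentially and MOMCl traps that phenoxide, any bis-ether or regioisomer being removed at this cheap stage.

Step 3
Reactants: 5 1-[3-hydroxy-4-(methoxymethoxy)phenyl]ethan-1-one
Product: 6 1-[3-(benzyloxy)-4-(methoxymethoxy)phenyl]ethan-1-one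
Conditions: BnBr (1.2 equiv), K2CO3 (2 equiv), DMF, 50 °C
Reagents that add atoms: benzyl bromide, BrCc1ccccc1
Why: Williamson ether synthesis on the only remaining phenol; carbonate is too weak to enolise the methyl ketone and the MOM acetal is stable to base.

Step 4
Reactants: 6 1-[3-(benzyloxy)-4-(methoxymethoxy)phenyl]ethan-1-one
Product: 9 1-[3-(benzyloxy)-4-(methoxymethoxy)phenyl]-2-hydroxyethan-1-one, via trimethylsilyl enol ether 7 (not isolated), via silyloxy ketone 8 (not isolated)
Conditions: LiN(SiMe3)2 (1.2 equiv), Me3SiCl (1.3 equiv), THF, −78 → 0 °C; crude 7, mCPBA (1.1 equiv), CH2Cl2, −10 → 0 °C; citric acid (cat.), MeOH, rt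
Reagents that add atoms: mCPBA, O=C(OO)c1cccc(Cl)c1 (the new oxygen); Me3SiCl, C[Si](C)(C)Cl (silicon of 7 and 8 only)
Why: Rubottom oxidation: the only possible enolate is silylated, the electron-rich enol ether is epoxidised far faster than the aryl ketone could undergo Baeyer–Villiger oxidation, 1,4-silyl migration gives 8, and mild methanolysis frees the primary alcohol without touching MOM or benzyl.

Step 5
Reactants: 9 1-[3-(benzyloxy)-4-(methoxymethoxy)phenyl]-2-hydroxyethan-1-one
Product: 10 1-[3-(benzyloxy)-4-(methoxymethoxy)phenyl]-2-(methoxymethoxy)ethan-1-one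
Conditions: MOMCl (1.5 equiv), i-Pr2NEt (2 equiv), CH2Cl2, 0 °C → rt
Reagents that add atoms: chloromethyl methyl ether (MOMCl), COCCl
Why: O-Alkylation (acetal formation) of the primary alcohol with MOMCl under a hindered amine base, conditions too mild to enolise or dimerise the α-hydroxy ketone.

Step 6
Reactants: 3 2,6-difluoro-4-(methoxymethoxy)benzoic acid; 10 1-[3-(benzyloxy)-4-(methoxymethoxy)phenyl]-2-(methoxymethoxy)ethan-1-one
Product: 13 1-[3-(benzyloxy)-4-(methoxymethoxy)phenyl]-3-[2,6-difluoro-4-(methoxymethoxy)phenyl]-2-(methoxymethoxy)propane-1,3-dione (racemic), via acid chloride 11 (not isolated), via lithium Z-enolate 12 (not isolated)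
Conditions: 3, Me2C=C(Cl)NMe2 (1.1 equiv), CH2Cl2, 0 °C → rt; separately 10, LiN(SiMe3)2 (2.1 equiv), THF, −78 °C; solution of 11 (1.15 equiv) added, −78 → −20 °C; aq NH4Cl
Reagents that add atoms: 1-chloro-N,N,2-trimethylprop-1-en-1-amine, CC(C)=C(Cl)N(C)C (chlorine of 11 only); LiN(SiMe3)2, [Li+].C[Si](C)(C)[N-][Si](C)(C)C (lithium of 12 only)
Why: Claisen-type C-acylation of a preformed lithium enolate by an aroyl chloride: the α-chloroenamine makes the acid chloride without releasing HCl (which would strip the aryl MOM ether), the lithium-chelated Z-enolate in THF favours C- over O-acylation, the second equivalent of base stores the more acidic product as a tight lithium chelate that neither reacts on nor cyclises in the cold, and the new C2 stereocentre forms racemic and is erased in step 7.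

Step 7
Reactants: 13 1-[3-(benzyloxy)-4-(methoxymethoxy)phenyl]-3-[2,6-difluoro-4-(methoxymethoxy)phenyl]-2-(methoxymethoxy)propane-1,3-dione (racemic)
Product: 14 2-[3-(benzyloxy)-4-(methoxymethoxy)phenyl]-5-fluoro-3,7-bis(methoxymethoxy)-4H-chromen-4-one
Conditions: Cs2CO3 (1.5 equiv), dry amine-free DMF (0.05 M), 4 Å molecular sieves, 70 °C, Ar
Reagents that add atoms: none
Why: Cs2CO3 removes the C2–H of 13, and in DMF the loosely paired caesium enolate can turn about the bond that becomes C3–C4 until the oxygen on the ring B carbonyl carbon faces a C–F carbon of ring A; addition there gives a Meisenheimer anion whose charge runs through C4a into the C4 carbonyl, and loss of fluoride completes the O1–C8a bond. The closest known reaction type is the metal-free, carbonate-mediated intramolecular SNAr O-arylation of 1-(2-haloaryl)-1,3-diketones to chromones and flavones. Ring C closes as a six-membered ring by addition–elimination: the addition is 6-endo-trig with respect to the C8a=C4a–C4=O acceptor, which lies inside the new ring as in the oxa-Michael closure of 2'-hydroxychalcones, while the C–F bond that finally breaks is exocyclic. No stereocentre is formed, and the racemic C2 centre of 13 ends as the sp2 carbon C3. The step needs O- over C-arylation and the right enolate oxygen, both secured by ring size because the central carbon or the oxygen next to ring A could only form four-membered rings, and it needs no regiocontrol because the two C–F carbons are interchanged by rotation of the aroyl ring. The 4-OMOM group is meta to both C–F carbons and so stays off the charge-bearing positions, the second fluorine adds inductive activation, and dilution with exclusion of water holds back intermolecular substitution and retro-Claisen cleavage.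

Step 8
Reactants: 14 2-[3-(benzyloxy)-4-(methoxymethoxy)phenyl]-5-fluoro-3,7-bis(methoxymethoxy)-4H-chromen-4-one
Product: 15 5-(benzyloxy)-2-[3-(benzyloxy)-4-(methoxymethoxy)phenyl]-3,7-bis(methoxymethoxy)-4H-chromen-4-one
Conditions: BnOH (1.5 equiv), NaH (1.4 equiv), dry THF, 0 °C; then 14, 0 → 45 °C
Reagents that add atoms: benzyl alcohol, OCc1ccccc1
Why: Intermolecular SNAr (addition–elimination): C5–F is ortho to the C4 acyl carbon through C4a, the donor oxygens at C7 and O1 are meta to C5 and thus off the charge-bearing positions, sodium bridging between the C4 oxygen and the alkoxide steers delivery to the peri position, and under anhydrous conditions addition at C2 is reversible whereas loss of fluoride is not.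

Step 9
Reactants: 15 5-(benzyloxy)-2-[3-(benzyloxy)-4-(methoxymethoxy)phenyl]-3,7-bis(methoxymethoxy)-4H-chromen-4-one
Product: 16 5-(benzyloxy)-2-[3-(benzyloxy)-4-hydroxyphenyl]-3,7-dihydroxy-4H-chromen-4-one
Conditions: HCl (cat., ca. 0.5 M), MeOH–THF (3:1), 40 °C
Reagents that add atoms: none
Why: Acid-catalysed transacetalisation (MOM cleavage): all three MOM groups sit on phenolic or enolic oxygens and leave readily, methanol captures the CH2 unit as dimethoxymethane so that no formaldehyde can attack the nucleophilic C6 and C8 positions, and the benzyl ethers, including the peri 5-O-benzyl group that needs hot concentrated acid or a Lewis acid, should persist.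

Step 10
Reactants: 16 5-(benzyloxy)-2-[3-(benzyloxy)-4-hydroxyphenyl]-3,7-dihydroxy-4H-chromen-4-one
Product: 17 tris(triethylammonium) 5,3'-di-O-benzylquercetin 3,4',7-trisulfate
Conditions: Et3N·SO3 (12 equiv), Et3N (3 equiv), N,N-dimethylacetamide, 65 °C, Ar; Sephadex LH-20 (MeOH)
Reagents that add atoms: sulfur trioxide–triethylamine complex, CC[N+](CC)(CC)S(=O)(=O)[O-]
Why: O-Sulfation of phenols with an amine–SO3 complex: every hydroxyl still free is a site that the target carries as sulfate, so excess reagent can drive the reaction to completion without any selectivity (the hydrogen-bonded 3-OH being the slowest), the triethylammonium counter-ions and two benzyl groups keep the trianion soluble and purifiable, and argon protects the oxidation-prone 3-hydroxyflavone.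

Step 11
Reactants: 17 tris(triethylammonium) 5,3'-di-O-benzylquercetin 3,4',7-trisulfate
Product: 19 quercetin 3,4',7-tris(hydrogen sulfate), via debenzylated triethylammonium salt 18 (not isolated)
Conditions: H2 (1 atm), Pd/C (10 wt % Pd), MeOH–H2O (4:1), rt; filtration; sulfonic acid cation-exchange resin (H+ form), H2O, 0–4 °C; freeze-drying at once
Reagents that add atoms: none
Why: Catalytic hydrogenolysis of aryl benzyl ethers in neutral medium, to which sulfate monoester anions and the tetrasubstituted C2=C3 bond of the pyrone are inert, followed by cation exchange that swaps Et3NH+ for H+; cold handling and immediate freeze-drying limit acid-catalysed loss of the labile 3-O-sulfate.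

Compound list
1 | 2,6-difluoro-4-hydroxybenzoic acid | O=C(O)c1c(F)cc(O)cc1F | starting material
2 | methoxymethyl 2,6-difluoro-4-(methoxymethoxy)benzoate | COCOC(=O)c1c(F)cc(OCOC)cc1F | intermediate
3 | 2,6-difluoro-4-(methoxymethoxy)benzoic acid | O=C(O)c1c(F)cc(OCOC)cc1F | intermediate
4 | 3',4'-dihydroxyacetophenone | CC(=O)c1ccc(O)c(O)c1 | starting material
5 | 1-[3-hydroxy-4-(methoxymethoxy)phenyl]ethan-1-one | CC(=O)c1ccc(OCOC)c(O)c1 | intermediate
6 | 1-[3-(benzyloxy)-4-(methoxymethoxy)phenyl]ethan-1-one | CC(=O)c1ccc(OCOC)c(OCc2ccccc2)c1 | intermediate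
7 | ({1-[3-(benzyloxy)-4-(methoxymethoxy)phenyl]ethenyl}oxy)trimethylsilane | C=C(O[Si](C)(C)C)c1ccc(OCOC)c(OCc2ccccc2)c1 | intermediate
8 | 1-[3-(benzyloxy)-4-(methoxymethoxy)phenyl]-2-[(trimethylsilyl)oxy]ethan-1-one | C[Si](C)(C)OCC(=O)c1ccc(OCOC)c(OCc2ccccc2)c1 | intermediate
9 | 1-[3-(benzyloxy)-4-(methoxymethoxy)phenyl]-2-hydroxyethan-1-one | O=C(CO)c1ccc(OCOC)c(OCc2ccccc2)c1 | intermediate
10 | 1-[3-(benzyloxy)-4-(methoxymethoxy)phenyl]-2-(methoxymethoxy)ethan-1-one | COCOCC(=O)c1ccc(OCOC)c(OCc2ccccc2)c1 | intermediate
11 | 2,6-difluoro-4-(methoxymethoxy)benzoyl chloride | O=C(Cl)c1c(F)cc(OCOC)cc1F | intermediate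
12 | lithium (Z)-1-[3-(benzyloxy)-4-(methoxymethoxy)phenyl]-2-(methoxymethoxy)ethen-1-olate | [Li+].[O-]/C(=C\OCOC)c1ccc(OCOC)c(OCc2ccccc2)c1 | intermediate
13 | 1-[3-(benzyloxy)-4-(methoxymethoxy)phenyl]-3-[2,6-difluoro-4-(methoxymethoxy)phenyl]-2-(methoxymethoxy)propane-1,3-dione (racemic, enolisable) | COCOC(C(=O)c1c(F)cc(OCOC)cc1F)C(=O)c1ccc(OCOC)c(OCc2ccccc2)c1 | intermediate
14 | 2-[3-(benzyloxy)-4-(methoxymethoxy)phenyl]-5-fluoro-3,7-bis(methoxymethoxy)-4H-chromen-4-one | O=c1c(OCOC)c(-c2ccc(OCOC)c(OCc3ccccc3)c2)oc2cc(OCOC)cc(F)c12 | intermediate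
15 | 5-(benzyloxy)-2-[3-(benzyloxy)-4-(methoxymethoxy)phenyl]-3,7-bis(methoxymethoxy)-4H-chromen-4-one | O=c1c(OCOC)c(-c2ccc(OCOC)c(OCc3ccccc3)c2)oc2cc(OCOC)cc(OCc3ccccc3)c12 | intermediate
16 | 5-(benzyloxy)-2-[3-(benzyloxy)-4-hydroxyphenyl]-3,7-dihydroxy-4H-chromen-4-one | O=c1c(O)c(-c2ccc(O)c(OCc3ccccc3)c2)oc2cc(O)cc(OCc3ccccc3)c12 | intermediate
17 | tris(triethylammonium) 5,3'-di-O-benzylquercetin 3,4',7-trisulfate | O=c1c(OS(=O)(=O)[O-])c(-c2ccc(OS(=O)(=O)[O-])c(OCc3ccccc3)c2)oc2cc(OS(=O)(=O)[O-])cc(OCc3ccccc3)c12.CC[NH+](CC)CC.CC[NH+](CC)CC.CC[NH+](CC)CC | intermediate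
18 | tris(triethylammonium) quercetin 3,4',7-trisulfate | O=c1c(OS(=O)(=O)[O-])c(-c2ccc(OS(=O)(=O)[O-])c(O)c2)oc2cc(OS(=O)(=O)[O-])cc(O)c12.CC[NH+](CC)CC.CC[NH+](CC)CC.CC[NH+](CC)CC | intermediate
19 | quercetin 3,4',7-tris(hydrogen sulfate) | O=c1c(OS(=O)(=O)O)c(-c2ccc(OS(=O)(=O)O)c(O)c2)oc2cc(OS(=O)(=O)O)cc(O)c12 | target

Total step count: 11. Longest linear sequence: 10 steps (4 → 19, steps 2–11); step 1 is the short ring A branch that joins at step 6.

Steps most likely to fail

Step 7. The closure may stall because the negative charge of the enolate is shared with the very carbonyl that has to activate ring A. On long heating, traces of hydroxide may then cleave the poorly enolised 2-alkoxy diketone by retro-Claisen fragmentation. The fallback sets out from 6 (together with 11) and comes back at 14. It takes the C3 oxygen out of the closure substrate and adds it after ring formation.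
- 6 would be C-acylated with 11 [LiN(SiMe3)2 (2.1 equiv), THF, −78 °C] to the fully enolised, cleavage-resistant 1-[3-(benzyloxy)-4-(methoxymethoxy)phenyl]-3-[2,6-difluoro-4-(methoxymethoxy)phenyl]propane-1,3-dione F1. This is the substrate type for which carbonate-mediated halide displacement is best established.
- K2CO3 in DMF at 80 °C should give 2-[3-(benzyloxy)-4-(methoxymethoxy)phenyl]-5-fluoro-7-(methoxymethoxy)-4H-chromen-4-one F2.
- Dimethyldioxirane (acetone–CH2Cl2, 0 °C) should epoxidise C2=C3 to 2-[3-(benzyloxy)-4-(methoxymethoxy)phenyl]-2,3-epoxy-5-fluoro-7-(methoxymethoxy)chroman-4-one F3.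
- A trace of p-TsOH isomerises this to 2-[3-(benzyloxy)-4-(methoxymethoxy)phenyl]-5-fluoro-3-hydroxy-7-(methoxymethoxy)-4H-chromen-4-one F4.
- MOMCl/i-Pr2NEt then gives 14.

Step 8. Benzyl oxide may add at C2 and open ring C, or substitution at C5 may be too slow because the C4 carbonyl is only a vinylogous ester carbonyl. The fallback sets out from 11 and comes back at 15. It makes the C5–O bond on a benzoate before ring C exists, so that the pyrone never meets an alkoxide.
- 11 is added to NaOCH2Ph (2 equiv, THF, 0 °C). Esterification gives benzyl 2,6-difluoro-4-(methoxymethoxy)benzoate F5.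
- The second equivalent displaces one of the two equivalent ortho fluorides (ester exchange being degenerate) to give benzyl 2-(benzyloxy)-6-fluoro-4-(methoxymethoxy)benzoate F6.
- KOH in aqueous dioxane at 60 °C gives 2-(benzyloxy)-6-fluoro-4-(methoxymethoxy)benzoic acid F7.
- The α-chloroenamine of step 6 converts this into 2-(benzyloxy)-6-fluoro-4-(methoxymethoxy)benzoyl chloride F8.
- F8 acylates enolate 12 to 1-[2-(benzyloxy)-6-fluoro-4-(methoxymethoxy)phenyl]-3-[3-(benzyloxy)-4-(methoxymethoxy)phenyl]-2-(methoxymethoxy)propane-1,3-dione F9.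
- Cs2CO3 in DMF closes ring C on the single remaining C–F carbon and should give 15 directly.

Step 6. O-Acylation of the enolate, proton transfer from product to unreacted enolate, or consumption of the acid chloride by the excess amide base may erode the C-acylation. The fallback sets out from 10 (as its enolate 12) and comes back at 13. It replaces acylation by aldol addition and oxidation.
- Commercial 2,6-difluoro-4-hydroxybenzaldehyde is protected (MOMCl, i-Pr2NEt, CH2Cl2) as 2,6-difluoro-4-(methoxymethoxy)benzaldehyde F10.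
- Enolate 12 (one equivalent of base suffices) adds to it at −78 °C, where only C-attack is productive. This gives 1-[3-(benzyloxy)-4-(methoxymethoxy)phenyl]-3-[2,6-difluoro-4-(methoxymethoxy)phenyl]-3-hydroxy-2-(methoxymethoxy)propan-1-one F11 as a mixture of racemic diastereomers, both centres being lost later.
- 2-Iodoxybenzoic acid (EtOAc, 75 °C) oxidises the benzylic alcohol to 13.

Further compounds
F1 | step 7 | 1-[3-(benzyloxy)-4-(methoxymethoxy)phenyl]-3-[2,6-difluoro-4-(methoxymethoxy)phenyl]propane-1,3-dione | O=C(CC(=O)c1c(F)cc(OCOC)cc1F)c1ccc(OCOC)c(OCc2ccccc2)c1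
F2 | step 7 | 2-[3-(benzyloxy)-4-(methoxymethoxy)phenyl]-5-fluoro-7-(methoxymethoxy)-4H-chromen-4-one | O=c1cc(-c2ccc(OCOC)c(OCc3ccccc3)c2)oc2cc(OCOC)cc(F)c12
F3 | step 7 | 2-[3-(benzyloxy)-4-(methoxymethoxy)phenyl]-2,3-epoxy-5-fluoro-7-(methoxymethoxy)chroman-4-one (racemic, cis-fused) | O=C1c2c(F)cc(OCOC)cc2OC2(c3ccc(OCOC)c(OCc4ccccc4)c3)OC12
F4 | step 7 | 2-[3-(benzyloxy)-4-(methoxymethoxy)phenyl]-5-fluoro-3-hydroxy-7-(methoxymethoxy)-4H-chromen-4-one | O=c1c(O)c(-c2ccc(OCOC)c(OCc3ccccc3)c2)oc2cc(OCOC)cc(F)c12
F5 | step 8 | benzyl 2,6-difluoro-4-(methoxymethoxy)benzoate | O=C(OCc1ccccc1)c1c(F)cc(OCOC)cc1F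
F6 | step 8 | benzyl 2-(benzyloxy)-6-fluoro-4-(methoxymethoxy)benzoate | O=C(OCc1ccccc1)c1c(F)cc(OCOC)cc1OCc1ccccc1
F7 | step 8 | 2-(benzyloxy)-6-fluoro-4-(methoxymethoxy)benzoic acid | O=C(O)c1c(F)cc(OCOC)cc1OCc1ccccc1
F8 | step 8 | 2-(benzyloxy)-6-fluoro-4-(methoxymethoxy)benzoyl chloride | O=C(Cl)c1c(F)cc(OCOC)cc1OCc1ccccc1
F9 | step 8 | 1-[2-(benzyloxy)-6-fluoro-4-(methoxymethoxy)phenyl]-3-[3-(benzyloxy)-4-(methoxymethoxy)phenyl]-2-(methoxymethoxy)propane-1,3-dione (racemic) | COCOC(C(=O)c1c(F)cc(OCOC)cc1OCc1ccccc1)C(=O)c1ccc(OCOC)c(OCc2ccccc2)c1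
F10 | step 6 | 2,6-difluoro-4-(methoxymethoxy)benzaldehyde | O=Cc1c(F)cc(OCOC)cc1F
F11 | step 6 | 1-[3-(benzyloxy)-4-(methoxymethoxy)phenyl]-3-[2,6-difluoro-4-(methoxymethoxy)phenyl]-3-hydroxy-2-(methoxymethoxy)propan-1-one (mixture of racemic diastereomers) | COCOC(C(O)c1c(F)cc(OCOC)cc1F)C(=O)c1ccc(OCOC)c(OCc2ccccc2)c1
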